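The route rests on disconnecting the ring at C1–C2 and C2–C3 and the ester arm at C7–C8. In ring C1(quaternary)–C2(=O)–C3=C4–C5–C6 the ring carbonyl C2 and the ester carbonyl C8 both flank C1, so each can come from CO. One palladium-catalysed double carbonylation of an acyclic (Z)-vinyl iodide (C3) tethered to the 1,1-disubstituted C1=C7 alkene closes the cyclohexenone, creates the quaternary stereocentre and installs CH2CO2Me. The precursor is a (Z)-1-iodo-1,5-diene carrying the bis-silylated dihydroxygeranylgeranyl chain, with C5 masked as an (S)-silyl ether that also steers the new centre and is oxidised to the second ketone afterwards.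

Key step: step 14

Remarks on the chemistry (before the steps)
- Numbering: ring C1 (quaternary, R), C2 (C=O), C3=C4, C5, C6H2; ester arm C7H2–C8O2Me; side chain C1′–C16′ (all-E, 12′S,13′R anti-diol).
- Abbreviations: TBS = tert-butyldimethylsilyl; TES = triethylsilyl; GG* = (2E,6E,10E,12S,13R)-12,13-bis(tert-butyldimethylsilyloxy)-3,7,11,15-tetramethylhexadeca-2,6,10,14-tetraen-1-yl.
- Precursor design: a free (Z)-β-iodoenone with the doubly activated C6 methylene is expected, under palladium/CO/amine, to lactonise to a γ-alkylidene butenolide (O-acylation of its enol by the acylpalladium unit), to shift the C1=C7 alkene into conjugation and to exchange iodide by addition–elimination. The iodo-dienone is therefore made (23) but reduced and silylated before the cascade. The C5 silyl ether removes these pathways, acts as control element for C1, and is oxidised back afterwards to the bis-silyl enedione (28).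
- Assumption: (+)-Ipc2BOMe, 1-(trimethylsilyl)propyne and ethyl (Z)-3-iodoacrylate are purchased.

Step 1
Reactants: 1 geranyl acetate
Product: 3 (2E,6E)-3,7-dimethyl-8-oxoocta-2,6-dien-1-yl acetate, via hydroxy acetate 2 (not isolated)
Conditions: SeO2 (cat.), t-BuOOH, salicylic acid (cat.), CH2Cl2, rt; then MnO2, CH2Cl2, rt
Reagents that add atoms: tert-butyl hydroperoxide, CC(C)(C)OO
Why: Selenium dioxide allylic oxidation (ene reaction then [2,3]-sigmatropic shift) should attack only the (E)-methyl group of the electron-rich terminal alkene, the alkene next to the acetate being deactivated, and MnO2 allylic oxidation then takes the alcohol on to the (E)-enal.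

Step 2
Reactants: 3 (2E,6E)-3,7-dimethyl-8-oxoocta-2,6-dien-1-yl acetate; 4 allyl(diisopropylamino)dimethylsilane
Product: 7 (2E,6E,8S,9R)-8,9-dihydroxy-3,7-dimethylundeca-2,6,10-trien-1-yl acetate, via silylallyl borane 5 (not isolated), via anti silyl alcohol 6 (not isolated)
Conditions: 4, n-BuLi, TMEDA, Et2O, 0 °C; (+)-Ipc2BOMe [from (−)-α-pinene], −78 °C; BF3·OEt2; 3, −78 °C; then H2O2, KF, KHCO3, THF/MeOH, rt
Reagents that add atoms: hydrogen peroxide, OO
Why: γ-Silylallylboration through a chair Zimmerman–Traxler transition state places the (E)-silyl group anti to the new hydroxyl while the isopinocampheyl groups derived from (−)-α-pinene direct the reagent to the Re face of the enal (8S), and Tamao oxidation then replaces silicon by hydroxyl with retention (9R).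

Step 3
Reactants: 7 (2E,6E,8S,9R)-8,9-dihydroxy-3,7-dimethylundeca-2,6,10-trien-1-yl acetate
Product: 8 (2E,6E,8S,9R)-8,9-dihydroxy-3,7,11-trimethyldodeca-2,6,10-trien-1-yl acetate
Conditions: 2-methyl-2-butene (cosolvent), second-generation Grubbs catalyst RuCl2(=CHPh)(PCy3)(H2IMes) (5 mol %), CH2Cl2, 35 °C
Reagents that add atoms: 2-methyl-2-butene, CC=C(C)C
Why: Olefin cross-metathesis with a large excess of 2-methyl-2-butene should exchange the methylene terminus of the only monosubstituted alkene for an isopropylidene group, the hindered trisubstituted alkenes of the chain being far less reactive toward the ruthenium alkylidene.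

Step 4
Reactants: 8 (2E,6E,8S,9R)-8,9-dihydroxy-3,7,11-trimethyldodeca-2,6,10-trien-1-yl acetate
Product: 9 (2E,6E,8S,9R)-8,9-bis(tert-butyldimethylsilyloxy)-3,7,11-trimethyldodeca-2,6,10-trien-1-yl acetate
Conditions: TBSOTf, 2,6-lutidine, CH2Cl2, −78 → 0 °C
Reagents that add atoms: tert-butyldimethylsilyl triflate, CC(C)(C)[Si](C)(C)OS(=O)(=O)C(F)(F)F
Why: Silylation with the silyl triflate should cap both secondary allylic hydroxyls, including the hindered second one, without touching the stereocentres or the acetate.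

Step 5
Reactants: 9 (2E,6E,8S,9R)-8,9-bis(tert-butyldimethylsilyloxy)-3,7,11-trimethyldodeca-2,6,10-trien-1-yl acetate
Product: 10 (2E,6E,8S,9R)-8,9-bis(tert-butyldimethylsilyloxy)-3,7,11-trimethyldodeca-2,6,10-trien-1-ol
Conditions: K2CO3, MeOH, 0 °C → rt
Reagents that add atoms: none
Why: Base-catalysed transesterification with methanol should free the primary allylic alcohol while the secondary silyl ethers are stable to carbonate.

Step 6
Reactants: 10 (2E,6E,8S,9R)-8,9-bis(tert-butyldimethylsilyloxy)-3,7,11-trimethyldodeca-2,6,10-trien-1-ol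
Product: 11 (2E,6E,8S,9R)-1-bromo-8,9-bis(tert-butyldimethylsilyloxy)-3,7,11-trimethyldodeca-2,6,10-triene
Conditions: CBr4, PPh3, 2,6-lutidine (cat.), CH2Cl2, 0 °C
Reagents that add atoms: carbon tetrabromide, BrC(Br)(Br)Br
Why: The Appel reaction should convert the primary allylic alcohol into the bromide by SN2 displacement of the oxyphosphonium ion without allylic transposition or loss of alkene geometry.

Step 7
Reactants: 11 (2E,6E,8S,9R)-1-bromo-8,9-bis(tert-butyldimethylsilyloxy)-3,7,11-trimethyldodeca-2,6,10-triene; 12 1-(trimethylsilyl)propyne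
Product: 15 (5E,9E,11S,12R)-11,12-bis(tert-butyldimethylsilyloxy)-6,10,14-trimethylpentadeca-5,9,13-trien-1-yne, via lithiated silylpropyne 13 (not isolated), via silyl enyne 14 (not isolated)
Conditions: 12, n-BuLi, THF, −78 → −20 °C; 11, −78 → 0 °C; then MeOH, K2CO3, rt
Reagents that add atoms: none
Why: SN2 alkylation of the propargylic lithium reagent at the primary allylic bromide should add three carbons with the (E)-alkene intact, and carbonate methanolysis then cleaves the alkynyl C–Si bond to give the terminal alkyne.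

Step 8
Reactants: 15 (5E,9E,11S,12R)-11,12-bis(tert-butyldimethylsilyloxy)-6,10,14-trimethylpentadeca-5,9,13-trien-1-yne; 16 3-chloro-2-(chloromethyl)prop-1-ene
Product: 18 3-chloro-2-GG*-prop-1-ene, via alkenylalane 17 (not isolated)
Conditions: Me3Al, Cp2ZrCl2 (0.25 equiv), CH2Cl2, 0 °C → rt; then 16 (4 equiv), Pd(PPh3)4 (5 mol %), THF, rt
Reagents that add atoms: trimethylaluminium, C[Al](C)C
Why: Zirconium-catalysed Negishi carboalumination should add methyl and aluminium syn across the terminal alkyne with methyl on the internal carbon, fixing the (E)-trisubstituted alkene, and palladium-catalysed alkenyl–allyl cross-coupling with the excess symmetrical dichloride then joins the alkenyl carbon to one allylic terminus with retention.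

Step 9
Reactants: 19 ethyl (Z)-3-iodoacrylate
Product: 20 (Z)-3-iodoprop-2-enal
Conditions: i-Bu2AlH (1.05 equiv), CH2Cl2, −78 °C; MeOH, aq. potassium sodium tartrate; used at once as a cold solution
Reagents that add atoms: none
Why: Low-temperature hydride reduction of the ester should stop at the aluminium hemiacetal, which releases the (Z)-aldehyde on work-up before it can isomerise.

Step 10
Reactants: 18 3-chloro-2-GG*-prop-1-ene; 20 (Z)-3-iodoprop-2-enal
Product: 22 (1Z,3RS)-1-iodo-5-GG*-hexa-1,5-dien-3-ol, via allylzinc chloride 21 (not isolated)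
Conditions: Zn dust, LiCl, THF, 25 °C; then 20, −78 °C
Reagents that add atoms: none
Why: Zinc insertion assisted by LiCl should give the allylic zinc chloride without homocoupling, and its carbonyl allylation (SE2′ addition through a six-membered transition state) at −78 °C gives the homoallylic alcohol as both C3 epimers, the symmetrical allyl unit allowing only one constitution.

Step 11
Reactants: 22 (1Z,3RS)-1-iodo-5-GG*-hexa-1,5-dien-3-ol
Product: 23 (1Z)-1-iodo-5-GG*-hexa-1,5-dien-3-one
Conditions: Dess–Martin periodinane, NaHCO3, CH2Cl2, 0 °C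
Reagents that add atoms: none
Why: Dess–Martin oxidation under bicarbonate buffering should give the ketone under neutral conditions that preserve the (Z)-iodoalkene and keep the 1,1-disubstituted alkene out of conjugation.

Step 12
Reactants: 23 (1Z)-1-iodo-5-GG*-hexa-1,5-dien-3-one
Product: 24 (1Z,3S)-1-iodo-5-GG*-hexa-1,5-dien-3-ol
Conditions: (R)-2-methyl-CBS-oxazaborolidine (0.5 equiv), catecholborane, toluene, −78 °C
Reagents that add atoms: none
Why: In this Corey–Bakshi–Shibata reduction the ketone should bind the (R)-oxazaborolidine with the iodovinyl group as the large substituent, so that hydride is delivered to one face and the carbinol centre is set as S, while catecholborane at −78 °C leaves the alkenes alone.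

Step 13
Reactants: 24 (1Z,3S)-1-iodo-5-GG*-hexa-1,5-dien-3-ol
Product: 25 (1Z,3S)-1-iodo-3-(triethylsilyloxy)-5-GG*-hexa-1,5-diene
Conditions: TESCl, imidazole, CH2Cl2, 0 °C
Reagents that add atoms: chlorotriethylsilane, CC[Si](CC)(CC)Cl
Why: Imidazole-promoted silylation should mask the secondary hydroxyl, which would otherwise lactonise the acylpalladium intermediate of the next step, as an ether that can later be removed in the presence of the TBS groups.

Step 14
Reactants: 25 (1Z,3S)-1-iodo-3-(triethylsilyloxy)-5-GG*-hexa-1,5-diene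
Product: 26 methyl 2-[(1R,5S)-1-GG*-2-oxo-5-(triethylsilyloxy)cyclohex-3-en-1-yl]acetate
Conditions: PdCl2(PPh3)2 (5 mol %), CO (40 atm), MeOH (5 equiv), Et3N (2 equiv), MeCN/toluene, 90 °C
Reagents that add atoms: carbon monoxide, [C-]#[O+]; methanol, CO
Why: Proposed new method: zerovalent palladium formed from PdCl2(PPh3)2 under CO inserts into the C3–I bond, CO insertion gives the C2 acylpalladium species, syn-acylpalladation of the C1=C7 alkene forms C1–C2, and the C7 alkylpalladium, which has no β-hydrogen, takes up a second CO and is cleaved by methanol to forge C7–C8 as the methyl ester. The closest known reaction type is the non-stereoselective cyclic acylpalladation–alkoxycarbonylation of (Z)-iodo dienes and o-iodoaryl alkenes to five- and six-membered ketones bearing CH2CO2Me; new here is its use to set a quaternary stereocentre under 1,3-induction. The ring closes in the 6-exo-trig mode, C2 attacking the internal alkene carbon C1. The new stereocentre C1 is controlled by the C5 silyloxy stereocentre: in the half-chair transition state C7 must lie along the acyl–palladium bond (pseudoaxial), and the OSiEt3 group avoids the 1,3-diaxial position beside palladium by sitting pseudoequatorial, which should expose the alkene face leading to (1R,5S). The step needs CO insertion to outrun 5-exo carbopalladation and ring closure to outrun methanolysis of the first acyl complex; the (Z)-geometry holds C2 beside the tethered alkene, 40 atm of CO with only a small excess of methanol favours the required order, and the sp3 C5 ether removes the enolisable ketone that would trap the acyl complex as a butenolide.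

Step 15
Reactants: 26 methyl 2-[(1R,5S)-1-GG*-2-oxo-5-(triethylsilyloxy)cyclohex-3-en-1-yl]acetate
Product: 27 methyl 2-[(1R,5S)-1-GG*-5-hydroxy-2-oxocyclohex-3-en-1-yl]acetate
Conditions: PPTS (cat.), MeOH/CH2Cl2, 0 °C → rt
Reagents that add atoms: none
Why: Mild acid-catalysed methanolysis should cleave the less hindered triethylsilyl ether selectively while the two secondary TBS ethers and the methyl ester survive.

Step 16
Reactants: 27 methyl 2-[(1R,5S)-1-GG*-5-hydroxy-2-oxocyclohex-3-en-1-yl]acetate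
Product: 28 methyl 2-[(1R)-1-GG*-2,5-dioxocyclohex-3-en-1-yl]acetate
Conditions: Dess–Martin periodinane, NaHCO3, CH2Cl2, rt
Reagents that add atoms: none
Why: Dess–Martin oxidation of the ring allylic alcohol should give the ene-1,4-dione and erase the C5 stereocentre once it has served as control element, the quaternary C1 being unable to epimerise.

Step 17
Reactants: 28 methyl 2-[(1R)-1-GG*-2,5-dioxocyclohex-3-en-1-yl]acetate
Product: 29 methyl 2-[(1R)-1-[(2E,6E,10E,12S,13R)-12,13-dihydroxy-3,7,11,15-tetramethylhexadeca-2,6,10,14-tetraen-1-yl]-2,5-dioxocyclohex-3-en-1-yl]acetate (CNP0122011.2)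
Conditions: HF·pyridine, pyridine, THF, 0 °C → rt
Reagents that add atoms: none
Why: Fluoride-mediated desilylation with buffered HF·pyridine should remove both TBS ethers under non-basic conditions that the enedione, the methyl ester and the bis-allylic diol tolerate.

Compound list
1 | geranyl acetate | CC(=O)OC/C=C(\C)CCC=C(C)C | starting material
2 | (2E,6E)-8-hydroxy-3,7-dimethylocta-2,6-dien-1-yl acetate (formed in the flask) | CC(=O)OC/C=C(\C)CC/C=C(\C)CO | intermediate
3 | (2E,6E)-3,7-dimethyl-8-oxoocta-2,6-dien-1-yl acetate | CC(=O)OC/C=C(\C)CC/C=C(\C)C=O | intermediate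
4 | allyl(diisopropylamino)dimethylsilane | C=CC[Si](C)(C)N(C(C)C)C(C)C | starting material
5 | [(E)-3-[(diisopropylamino)dimethylsilyl]allyl]bis[(1S,2R,3S,5S)-isopinocampheyl]borane (formed in the flask) | C[C@@H]1[C@@H](B(C/C=C/[Si](C)(C)N(C(C)C)C(C)C)[C@H]3C[C@H]4C[C@@H]([C@@H]3C)C4(C)C)C[C@H]2C[C@@H]1C2(C)C | intermediate
6 | (2E,6E,8S,9R)-9-[(diisopropylamino)dimethylsilyl]-8-hydroxy-3,7-dimethylundeca-2,6,10-trien-1-yl acetate (formed in the flask as its borinate) | CC(=O)OC/C=C(\C)CC/C=C(\C)[C@H](O)[C@H]([Si](C)(C)N(C(C)C)C(C)C)C=C | intermediate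
7 | (2E,6E,8S,9R)-8,9-dihydroxy-3,7-dimethylundeca-2,6,10-trien-1-yl acetate | CC(=O)OC/C=C(\C)CC/C=C(\C)[C@H](O)[C@H](O)C=C | intermediate
8 | (2E,6E,8S,9R)-8,9-dihydroxy-3,7,11-trimethyldodeca-2,6,10-trien-1-yl acetate | CC(=O)OC/C=C(\C)CC/C=C(\C)[C@H](O)[C@H](O)C=C(C)C | intermediate
9 | (2E,6E,8S,9R)-8,9-bis(tert-butyldimethylsilyloxy)-3,7,11-trimethyldodeca-2,6,10-trien-1-yl acetate | CC(=O)OC/C=C(\C)CC/C=C(\C)[C@H](O[Si](C)(C)C(C)(C)C)[C@H](O[Si](C)(C)C(C)(C)C)C=C(C)C | intermediate
10 | (2E,6E,8S,9R)-8,9-bis(tert-butyldimethylsilyloxy)-3,7,11-trimethyldodeca-2,6,10-trien-1-ol | OC/C=C(\C)CC/C=C(\C)[C@H](O[Si](C)(C)C(C)(C)C)[C@H](O[Si](C)(C)C(C)(C)C)C=C(C)C | intermediate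
11 | (2E,6E,8S,9R)-1-bromo-8,9-bis(tert-butyldimethylsilyloxy)-3,7,11-trimethyldodeca-2,6,10-triene | BrC/C=C(\C)CC/C=C(\C)[C@H](O[Si](C)(C)C(C)(C)C)[C@H](O[Si](C)(C)C(C)(C)C)C=C(C)C | intermediate
12 | 1-(trimethylsilyl)propyne | CC#C[Si](C)(C)C | starting material
13 | 3-lithio-1-(trimethylsilyl)propyne (formed in the flask) | [Li]CC#C[Si](C)(C)C | intermediate
14 | trimethyl[(5E,9E,11S,12R)-11,12-bis(tert-butyldimethylsilyloxy)-6,10,14-trimethylpentadeca-5,9,13-trien-1-yn-1-yl]silane (formed in the flask) | C[Si](C)(C)C#CCC/C=C(\C)CC/C=C(\C)[C@H](O[Si](C)(C)C(C)(C)C)[C@H](O[Si](C)(C)C(C)(C)C)C=C(C)C | intermediate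
15 | (5E,9E,11S,12R)-11,12-bis(tert-butyldimethylsilyloxy)-6,10,14-trimethylpentadeca-5,9,13-trien-1-yne | C#CCC/C=C(\C)CC/C=C(\C)[C@H](O[Si](C)(C)C(C)(C)C)[C@H](O[Si](C)(C)C(C)(C)C)C=C(C)C | intermediate
16 | 3-chloro-2-(chloromethyl)prop-1-ene | C=C(CCl)CCl | starting material
17 | dimethyl[(1E,5E,9E,11S,12R)-11,12-bis(tert-butyldimethylsilyloxy)-2,6,10,14-tetramethylpentadeca-1,5,9,13-tetraen-1-yl]alumane (formed in the flask) | C[Al](C)/C=C(\C)CC/C=C(\C)CC/C=C(\C)[C@H](O[Si](C)(C)C(C)(C)C)[C@H](O[Si](C)(C)C(C)(C)C)C=C(C)C | intermediate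
18 | 3-chloro-2-GG*-prop-1-ene | ClCC(=C)C/C=C(\C)CC/C=C(\C)CC/C=C(\C)[C@H](O[Si](C)(C)C(C)(C)C)[C@H](O[Si](C)(C)C(C)(C)C)C=C(C)C | intermediate
19 | ethyl (Z)-3-iodoacrylate | CCOC(=O)/C=C\I | starting material
20 | (Z)-3-iodoprop-2-enal | O=C/C=C\I | intermediate
21 | (2-GG*-allyl)zinc chloride (formed in the flask) | Cl[Zn]CC(=C)C/C=C(\C)CC/C=C(\C)CC/C=C(\C)[C@H](O[Si](C)(C)C(C)(C)C)[C@H](O[Si](C)(C)C(C)(C)C)C=C(C)C | intermediate
22 | (1Z,3RS)-1-iodo-5-GG*-hexa-1,5-dien-3-ol (both C3 epimers) | I/C=C\C(O)CC(=C)C/C=C(\C)CC/C=C(\C)CC/C=C(\C)[C@H](O[Si](C)(C)C(C)(C)C)[C@H](O[Si](C)(C)C(C)(C)C)C=C(C)C | intermediate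
23 | (1Z)-1-iodo-5-GG*-hexa-1,5-dien-3-one | I/C=C\C(=O)CC(=C)C/C=C(\C)CC/C=C(\C)CC/C=C(\C)[C@H](O[Si](C)(C)C(C)(C)C)[C@H](O[Si](C)(C)C(C)(C)C)C=C(C)C | intermediate
24 | (1Z,3S)-1-iodo-5-GG*-hexa-1,5-dien-3-ol | I/C=C\[C@@H](O)CC(=C)C/C=C(\C)CC/C=C(\C)CC/C=C(\C)[C@H](O[Si](C)(C)C(C)(C)C)[C@H](O[Si](C)(C)C(C)(C)C)C=C(C)C | intermediate
25 | (1Z,3S)-1-iodo-3-(triethylsilyloxy)-5-GG*-hexa-1,5-diene (precursor of the key step) | I/C=C\[C@@H](O[Si](CC)(CC)CC)CC(=C)C/C=C(\C)CC/C=C(\C)CC/C=C(\C)[C@H](O[Si](C)(C)C(C)(C)C)[C@H](O[Si](C)(C)C(C)(C)C)C=C(C)C | intermediate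
26 | methyl 2-[(1R,5S)-1-GG*-2-oxo-5-(triethylsilyloxy)cyclohex-3-en-1-yl]acetate (product of the key step) | COC(=O)C[C@@]1(C/C=C(\C)CC/C=C(\C)CC/C=C(\C)[C@H](O[Si](C)(C)C(C)(C)C)[C@H](O[Si](C)(C)C(C)(C)C)C=C(C)C)C[C@H](O[Si](CC)(CC)CC)C=CC1=O | intermediate
27 | methyl 2-[(1R,5S)-1-GG*-5-hydroxy-2-oxocyclohex-3-en-1-yl]acetate | COC(=O)C[C@@]1(C/C=C(\C)CC/C=C(\C)CC/C=C(\C)[C@H](O[Si](C)(C)C(C)(C)C)[C@H](O[Si](C)(C)C(C)(C)C)C=C(C)C)C[C@H](O)C=CC1=O | intermediate
28 | methyl 2-[(1R)-1-GG*-2,5-dioxocyclohex-3-en-1-yl]acetate (bis-TBS ether of the target) | COC(=O)C[C@@]1(C/C=C(\C)CC/C=C(\C)CC/C=C(\C)[C@H](O[Si](C)(C)C(C)(C)C)[C@H](O[Si](C)(C)C(C)(C)C)C=C(C)C)CC(=O)C=CC1=O | intermediate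
29 | methyl 2-[(1R)-1-[(2E,6E,10E,12S,13R)-12,13-dihydroxy-3,7,11,15-tetramethylhexadeca-2,6,10,14-tetraen-1-yl]-2,5-dioxocyclohex-3-en-1-yl]acetate | COC(=O)C[C@@]1(C/C=C(\C)CC/C=C(\C)CC/C=C(\C)[C@H](O)[C@H](O)C=C(C)C)CC(=O)C=CC1=O | target

Total step count: 17
Longest linear sequence: 16 (steps 1–8 and 10–17; step 9 is a one-step side branch)

Steps most likely to fail

1. Step 14 (the proposed new method). What may go wrong: methanolysis of the first acylpalladium intermediate before ring closure, alkene insertion into the vinylpalladium bond before CO uptake (5-exo carbopalladation), or weak facial discrimination by the C5 silyloxy group during alkene insertion. Any C1 epimer of 26 is a ring diastereomer and should be separable before C5 is oxidised. Fallback by known enolate chemistry, setting out from alkyne 15 and coming back at 26: the alkenylalane from 15 (Me3Al, Cp2ZrCl2) is treated with n-BuLi and paraformaldehyde to give the allylic alcohol (2E,6E,10E,12S,13R)-12,13-bis(tert-butyldimethylsilyloxy)-3,7,11,15-tetramethylhexadeca-2,6,10,14-tetraen-1-ol F1, which the Appel reaction converts into the bromide GG*–Br F2. The known (S)-4-hydroxycyclohex-2-en-1-one F3 is silylated (TESCl, imidazole) to (S)-4-(triethylsilyloxy)cyclohex-2-en-1-one F4. Kinetic deprotonation at C6 with lithium diisopropylamide and alkylation with F2 gives the 6-alkylated enone (4S)-6-GG*-4-(triethylsilyloxy)cyclohex-2-en-1-one F5. A second enolisation followed by methyl bromoacetate builds the quaternary centre, the electrophile being expected to enter anti to the silyloxy group, and delivers 26.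

2. Step 12. What may go wrong: incomplete enantioface discrimination between the (Z)-iodovinyl group and the branched methylene substituent, or Z to E isomerisation of the iodoenone on the way to it. Fallback that forms the carbinol centre in the C–C bond-forming event instead of by ketone reduction, setting out from allyl chloride 18 (with aldehyde 20) and coming back at 24: palladium-catalysed borylation of 18 (B2pin2, Pd2(dba)3, THF) gives the allylboronate 2-(2-GG*-allyl)-4,4,5,5-tetramethyl-1,3,2-dioxaborolane F6. Chiral phosphoric acid-catalysed allylboration of 20 with F6 [(S)-TRIP, 5 mol %, toluene, −30 °C; the antipode of the acid that gives (R)-1-phenylbut-3-en-1-ol from benzaldehyde] should then give 24 directly, bypassing 22 and 23.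

3. Step 10. What may go wrong: Z to E isomerisation of the iodo-aldehyde or of the adduct promoted by zinc halide, or homocoupling during zinc insertion. Fallback that introduces iodine only after the carbon skeleton is complete, setting out from 18 and coming back at 23: indium-mediated Barbier addition of 18 to 3-(trimethylsilyl)propynal (In powder, NaI, DMF) gives the propargylic alcohol 5-GG*-1-(trimethylsilyl)hex-5-en-1-yn-3-ol F7. K2CO3 in methanol removes the silyl group to give 5-GG*-hex-5-en-1-yn-3-ol F8, and Dess–Martin oxidation gives the terminal ynone 5-GG*-hex-5-en-1-yn-3-one F9. Hydroiodination with NaI in acetic acid, an anti addition across the ynone, should then install the (Z)-β-iodoenone 23.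

Further compounds
F1 | step 14 | (2E,6E,10E,12S,13R)-12,13-bis(tert-butyldimethylsilyloxy)-3,7,11,15-tetramethylhexadeca-2,6,10,14-tetraen-1-ol | OC/C=C(\C)CC/C=C(\C)CC/C=C(\C)[C@H](O[Si](C)(C)C(C)(C)C)[C@H](O[Si](C)(C)C(C)(C)C)C=C(C)C
F2 | step 14 | (2E,6E,10E,12S,13R)-1-bromo-12,13-bis(tert-butyldimethylsilyloxy)-3,7,11,15-tetramethylhexadeca-2,6,10,14-tetraene | BrC/C=C(\C)CC/C=C(\C)CC/C=C(\C)[C@H](O[Si](C)(C)C(C)(C)C)[C@H](O[Si](C)(C)C(C)(C)C)C=C(C)C
F3 | step 14 | (S)-4-hydroxycyclohex-2-en-1-one | O=C1C=C[C@@H](O)CC1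
F4 | step 14 | (S)-4-(triethylsilyloxy)cyclohex-2-en-1-one | O=C1C=C[C@@H](O[Si](CC)(CC)CC)CC1
F5 | step 14 | (4S)-6-GG*-4-(triethylsilyloxy)cyclohex-2-en-1-one (C6 epimers) | O=C1C=C[C@@H](O[Si](CC)(CC)CC)CC1C/C=C(\C)CC/C=C(\C)CC/C=C(\C)[C@H](O[Si](C)(C)C(C)(C)C)[C@H](O[Si](C)(C)C(C)(C)C)C=C(C)C
F6 | step 12 | 2-(2-GG*-allyl)-4,4,5,5-tetramethyl-1,3,2-dioxaborolane | CC1(C)OB(CC(=C)C/C=C(\C)CC/C=C(\C)CC/C=C(\C)[C@H](O[Si](C)(C)C(C)(C)C)[C@H](O[Si](C)(C)C(C)(C)C)C=C(C)C)OC1(C)C
F7 | step 10 | 5-GG*-1-(trimethylsilyl)hex-5-en-1-yn-3-ol (both C3 epimers) | C[Si](C)(C)C#CC(O)CC(=C)C/C=C(\C)CC/C=C(\C)CC/C=C(\C)[C@H](O[Si](C)(C)C(C)(C)C)[C@H](O[Si](C)(C)C(C)(C)C)C=C(C)C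
F8 | step 10 | 5-GG*-hex-5-en-1-yn-3-ol (both C3 epimers) | C#CC(O)CC(=C)C/C=C(\C)CC/C=C(\C)CC/C=C(\C)[C@H](O[Si](C)(C)C(C)(C)C)[C@H](O[Si](C)(C)C(C)(C)C)C=C(C)C
F9 | step 10 | 5-GG*-hex-5-en-1-yn-3-one | C#CC(=O)CC(=C)C/C=C(\C)CC/C=C(\C)CC/C=C(\C)[C@H](O[Si](C)(C)C(C)(C)C)[C@H](O[Si](C)(C)C(C)(C)C)C=C(C)C
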